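Ring C of the flavanone is traced back to the flavone and cut at C4a–C4, C4–C3 and O1–C2. C4 is a lone carbonyl carbon between aryl carbon C4a and the C3–C2 pair that carries ring B, and C8a already holds O1. Ring C can therefore be assembled from CO, a terminal arylacetylene and an ortho-iodophenol. One palladium-catalysed operation forms all three bonds and the pyranone. The precursor is a hexasubstituted, mirror-symmetric 2-iodoresorcinol (5-OMe, 4,6-diprenyl), so it does not matter which hydroxyl closes the ring. C2 is set afterwards by ligand-controlled copper hydride reduction of the 5-O-protected flavone.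

Key step: step 7

Conventions: flavonoid numbering (O1, C2, C3, C4, C4a, C5–C8, C8a, ring B primed); prenyl = 3-methylbut-2-en-1-yl; MOM = methoxymethyl.

Assumption: the sense of induction in step 9 is inferred by spatial analogy with β-substituted cyclic enones, which points to the (S)-ligand for (2S). If the first run shows the opposite sense, the antipodal ligand is used and nothing else changes.

Step 1
Reactants: 1 methyl 2,4,6-trihydroxybenzoate; 2 prenyl bromide (1-bromo-3-methylbut-2-ene, 2 equiv)
Product: 3 methyl 2,4,6-trihydroxy-3,5-diprenylbenzoate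
Conditions: KOH (2.2 equiv), H2O, 0 °C to rt
Reagents that add atoms: none
Why: Base-mediated C-alkylation (SN2) of a phloroglucinol phenoxide: in water the oxygens are tied up by hydrogen bonding, so the soft allylic bromide should be taken up by the only two free ring carbons, C3 and C5, while the ester blocks the third position and tempers the ring enough to limit dearomatising over-alkylation.

Step 2
Reactants: 3 methyl 2,4,6-trihydroxy-3,5-diprenylbenzoate
Product: 4 methyl 2,6-dihydroxy-4-methoxy-3,5-diprenylbenzoate
Conditions: Me2SO4 (1.05 equiv), K2CO3 (1.1 equiv), acetone, rt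
Reagents that add atoms: dimethyl sulfate, COS(=O)(=O)OC
Why: Williamson O-methylation steered by acidity and chelation: the 4-OH lies para to the ester, is the most acidic and is the only hydroxyl not hydrogen-bonded to the ester group, so one equivalent of a hard methylating agent with a weak base should etherify it alone.

Step 3
Reactants: 4 methyl 2,6-dihydroxy-4-methoxy-3,5-diprenylbenzoate
Product: 6 5-methoxy-4,6-diprenylbenzene-1,3-diol, via carboxylic acid 5 (not isolated)
Conditions: KOH, MeOH/H2O, reflux, argon; then 1 M HCl to pH 5, 0 °C
Reagents that add atoms: none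
Why: Saponification followed by protodecarboxylation: the 2,6-dihydroxy-4-methoxybenzoic acid 5 is protonated at its ipso carbon with great ease and loses CO2 during hydrolysis or on neutralisation, a one-pot sequence well known for alkenyl-substituted resorcylate esters, and the basic medium spares the ortho-prenylphenol units that acid would close to chromans.

Step 4
Reactants: 6 5-methoxy-4,6-diprenylbenzene-1,3-diol
Product: 7 2-iodo-5-methoxy-4,6-diprenylbenzene-1,3-diol (2-iodo-5-methoxy-4,6-diprenylresorcinol)
Conditions: I2 (1.0 equiv, slow addition), NaHCO3, THF/H2O, 0 °C, dark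
Reagents that add atoms: iodine, II
Why: Electrophilic aromatic iodination of a resorcinol under mildly basic aqueous conditions: the one free ring carbon is ortho to both hydroxyls and para to the methoxy group, hence far more nucleophilic than a trisubstituted alkene, so one equivalent of I2 fed in slowly should be consumed at the ring before iodoetherification of a prenyl group can start.

Step 5
Reactants: 8 4-hydroxybenzaldehyde
Product: 9 4-(methoxymethoxy)benzaldehyde
Conditions: MOMCl, i-Pr2NEt, CH2Cl2, 0 °C to rt
Reagents that add atoms: chloromethyl methyl ether (MOMCl), COCCl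
Why: Phenol protection by O-alkylation with an α-chloro ether (MOM ether formation), giving an acetal that withstands the basic, nucleophilic and hydridic conditions of steps 6 to 9.

Step 6
Reactants: 9 4-(methoxymethoxy)benzaldehyde
Product: 10 1-ethynyl-4-(methoxymethoxy)benzene
Conditions: dimethyl (1-diazo-2-oxopropyl)phosphonate, K2CO3, MeOH, rt
Reagents that add atoms: dimethyl (1-diazo-2-oxopropyl)phosphonate, CC(=O)C(=[N+]=[N-])P(=O)(OC)OC
Why: Ohira–Bestmann variant of the Seyferth–Gilbert homologation: methanolysis of the reagent frees the dimethyl diazomethylphosphonate anion, which adds to the non-enolisable aldehyde, and Horner–Wadsworth–Emmons-type elimination, loss of N2 and a 1,2-hydride shift should give the terminal alkyne under conditions that leave the MOM ether alone.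

Step 7
Reactants: 7 2-iodo-5-methoxy-4,6-diprenylresorcinol; 10 1-ethynyl-4-(methoxymethoxy)benzene (1.3 equiv); 11 carbon monoxide
Product: 14 5-hydroxy-7-methoxy-4'-(methoxymethoxy)-6,8-diprenylflavone, via ynone 12 (not isolated), via enaminone 13 (not isolated)
Conditions: PdCl2(PPh3)2 (5 mol %), CO (20 bar), Et2NH, 120 °C, autoclave, no copper salt
Reagents that add atoms: none
Why: Zerovalent palladium formed in situ inserts into the C–I bond of 7, migratory insertion of CO gives an aroylpalladium iodide, and the amine-deprotonated alkyne 10 replaces iodide and is reductively eliminated as ynone 12, which creates C4a–C4 and C4–C3. Diethylamine then adds in conjugate fashion to 12 to give enaminone 13, whose C2 is attacked by a flanking phenol with expulsion of the amine, which creates O1–C2. The closest known reaction type is the palladium-catalysed carbonylative Sonogashira coupling–cyclisation of ortho-iodophenols with terminal arylacetylenes to flavones. Ring C closes in a 6-endo mode (formally 6-endo-dig on 12, in practice a 6-endo-trig addition–elimination on 13), and no stereocentre is formed. Two selectivities are needed: CO uptake must outrun direct coupling, which would end in a 2-arylbenzofuran, and this is favoured by the CO pressure, the absence of copper and the electron-rich, doubly ortho-substituted aryl group that migrates readily onto CO; and flavone must win over aurone, which the secondary amine secures because C2 is the only electrophilic carbon left in 13. Regiochemistry does not arise because 7 has a mirror plane through C–I and C–OMe, so whichever hydroxyl becomes O1 the other ends as the chelated 5-OH, and the prenyl groups sit meta to the metal-bearing carbon, out of reach for a Heck closure.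

Step 8
Reactants: 14 5-hydroxy-7-methoxy-4'-(methoxymethoxy)-6,8-diprenylflavone
Product: 15 7-methoxy-5,4'-bis(methoxymethoxy)-6,8-diprenylflavone
Conditions: NaH, MOMCl, DMF, 0 °C to rt
Reagents that add atoms: chloromethyl methyl ether (MOMCl), COCCl
Why: MOM ether formation after irreversible deprotonation: NaH breaks the 5-OH···O=C4 chelate and the small, reactive chloro ether reaches the hindered phenoxide, a masking that is needed because a free acidic phenol would quench the copper hydride of step 9 and its phenoxide would deactivate the enone.

Step 9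
Reactants: 15 7-methoxy-5,4'-bis(methoxymethoxy)-6,8-diprenylflavone
Product: 16 (2S)-7-methoxy-5,4'-bis(methoxymethoxy)-6,8-diprenylflavanone
Conditions: Cu(OAc)2·H2O (5 mol %), (S)-DTBM-SEGPHOS (5.5 mol %), (EtO)2MeSiH (1.5 equiv), t-BuOH (1.5 equiv), toluene, 0 °C to rt
Reagents that add atoms: none
Why: Ligand-controlled copper hydride asymmetric conjugate reduction (1,4-hydrosilylation), established for β,β-disubstituted cyclic enones and 2-substituted chromones: the chiral bisphosphine copper hydride should deliver hydride to the Re face of C2 and so set (2S), t-BuOH protonates the copper enolate at once so that it cannot expel O1, and the isolated prenyl alkenes are inert to this reagent.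

Step 10
Reactants: 16 (2S)-7-methoxy-5,4'-bis(methoxymethoxy)-6,8-diprenylflavanone
Product: 17 (2S)-5,4'-dihydroxy-7-methoxy-6,8-diprenylflavanone (CNP0121058.1)
Conditions: 3 M aq HCl, MeOH, 40 °C
Reagents that add atoms: none
Why: Acid-catalysed acetal solvolysis (transacetalisation to dimethoxymethane) removes both aryl MOM ethers, the mild acid leaves C2 untouched because flavanone racemisation runs through base-induced ring opening, and the liberated 5-OH is chelated to C4=O and thus a poor nucleophile towards the 6-prenyl group.

Compound list
1 | methyl 2,4,6-trihydroxybenzoate | COC(=O)c1c(O)cc(O)cc1O | starting material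
2 | prenyl bromide (1-bromo-3-methylbut-2-ene) | CC(C)=CCBr | starting material
3 | methyl 2,4,6-trihydroxy-3,5-diprenylbenzoate | COC(=O)c1c(O)c(CC=C(C)C)c(O)c(CC=C(C)C)c1O | intermediate
4 | methyl 2,6-dihydroxy-4-methoxy-3,5-diprenylbenzoate | COC(=O)c1c(O)c(CC=C(C)C)c(OC)c(CC=C(C)C)c1O | intermediate
5 | 2,6-dihydroxy-4-methoxy-3,5-diprenylbenzoic acid (not isolated) | O=C(O)c1c(O)c(CC=C(C)C)c(OC)c(CC=C(C)C)c1O | intermediate
6 | 5-methoxy-4,6-diprenylbenzene-1,3-diol | COc1c(CC=C(C)C)c(O)cc(O)c1CC=C(C)C | intermediate
7 | 2-iodo-5-methoxy-4,6-diprenylbenzene-1,3-diol | COc1c(CC=C(C)C)c(O)c(I)c(O)c1CC=C(C)C | intermediate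
8 | 4-hydroxybenzaldehyde | O=Cc1ccc(O)cc1 | starting material
9 | 4-(methoxymethoxy)benzaldehyde | COCOc1ccc(C=O)cc1 | intermediate
10 | 1-ethynyl-4-(methoxymethoxy)benzene | C#Cc1ccc(OCOC)cc1 | intermediate
11 | carbon monoxide | [C-]#[O+] | starting material
12 | 1-(2,6-dihydroxy-4-methoxy-3,5-diprenylphenyl)-3-[4-(methoxymethoxy)phenyl]prop-2-yn-1-one (not isolated) | COc1c(CC=C(C)C)c(O)c(C(=O)C#Cc2ccc(OCOC)cc2)c(O)c1CC=C(C)C | intermediate
13 | 3-(diethylamino)-1-(2,6-dihydroxy-4-methoxy-3,5-diprenylphenyl)-3-[4-(methoxymethoxy)phenyl]prop-2-en-1-one (not isolated, alkene geometry undefined) | COc1c(CC=C(C)C)c(O)c(C(=O)C=C(N(CC)CC)c2ccc(OCOC)cc2)c(O)c1CC=C(C)C | intermediate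
14 | 5-hydroxy-7-methoxy-4'-(methoxymethoxy)-6,8-diprenylflavone | COc1c(CC=C(C)C)c(O)c2c(c1CC=C(C)C)oc(-c1ccc(OCOC)cc1)cc2=O | intermediate
15 | 7-methoxy-5,4'-bis(methoxymethoxy)-6,8-diprenylflavone | COc1c(CC=C(C)C)c(OCOC)c2c(c1CC=C(C)C)oc(-c1ccc(OCOC)cc1)cc2=O | intermediate
16 | (2S)-7-methoxy-5,4'-bis(methoxymethoxy)-6,8-diprenylflavanone | COc1c(CC=C(C)C)c(OCOC)c2c(c1CC=C(C)C)O[C@H](c1ccc(OCOC)cc1)CC2=O | intermediate
17 | (2S)-5,4'-dihydroxy-7-methoxy-6,8-diprenylflavanone | COc1c(CC=C(C)C)c(O)c2c(c1CC=C(C)C)O[C@H](c1ccc(O)cc1)CC2=O | target

Total step count: 10. Longest linear sequence: 8 (steps 1–4 and 7–10).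

Steps most likely to fail

Step 7. Several processes could go wrong:
- Oxidative addition into the hindered, very electron-rich C–I bond may be slow and give way to hydrodeiodination.
- The aroylpalladium species may be intercepted by diethylamine (amide formation).
- Coupling may proceed without CO uptake.

The fallback builds the same carbon framework by polar chemistry, without palladium or CO. It sets out from 6 and 10 and comes back at 15, so steps 4, 7 and 8 are bypassed. Resorcinol 6 is converted with NaH and MOMCl into 3-methoxy-1,5-bis(methoxymethoxy)-2,4-diprenylbenzene F1. Alkyne 10 is lithiated (n-BuLi, THF, −78 °C) and acylated with N-methoxy-N-methylcarbamoyl chloride to the alkynyl Weinreb amide F2. Directed ortho-lithiation of F1 at its only aromatic C–H, between the two MOM ethers (n-BuLi, THF, 0 °C), and addition to F2 should give the tris-MOM ynone F3. Diethylamine in ethanol at rt turns this into the tris-MOM enaminone F4. Methanolic HCl then strips the three MOM groups, and a freed phenol displaces the amine at C2 to give 5,4'-dihydroxy-7-methoxy-6,8-diprenylflavone F5. NaH with excess MOMCl converts F5 into 15.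

Step 9. Several processes could go wrong:
- The vinylogous-ester type acceptor may react sluggishly.
- Facial discrimination may be poor with the flat 2-aryl group.
- The copper enolate may expel O1, which opens the ring, invites further reduction and erodes the enantiomeric purity.
- C4=O may be over-reduced.

The fallback replaces asymmetric induction by resolution. It sets out from 15 and comes back at 16. Reduction with an achiral catalyst (Cu(OAc)2·H2O, 1,2-bis(diphenylphosphino)benzene, (EtO)2MeSiH, t-BuOH, toluene) should give the racemic bis-MOM flavanone F6. Kinetic resolution follows by Noyori asymmetric transfer hydrogenation (RuCl(p-cymene)[(R,R)-TsDPEN], HCO2H/Et3N, rt), a method known for racemic flavanones. It should reduce the (2R) enantiomer to the cis-(2R,4R)-flavan-4-ol F7 and leave (2S)-ketone 16, which is separated by chromatography.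

Step 4. The iodinating agent may attack a prenyl double bond, with capture by the neighbouring phenol (iodoetherification), or iodine may be lost from the electron-rich ring during isolation. The fallback places iodine through a carbanion, so no free phenol ever meets an electrophilic iodine source. It sets out from 6 and comes back at 7. NaH and 2-(trimethylsilyl)ethoxymethyl chloride give the bis-SEM ether F8. Directed ortho-lithiation between the two acetal oxygens (n-BuLi, THF, 0 °C) and a quench with I2 at −78 °C give the bis-SEM iodide F9. Fluoride (TBAF, THF/DMPU, 50 °C) frees both phenols without acid, which avoids protodeiodination and chroman formation.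

Further compounds
F1 | step 7 | 3-methoxy-1,5-bis(methoxymethoxy)-2,4-diprenylbenzene | COc1c(CC=C(C)C)c(OCOC)cc(OCOC)c1CC=C(C)C
F2 | step 7 | N-methoxy-N-methyl-3-[4-(methoxymethoxy)phenyl]prop-2-ynamide | CON(C)C(=O)C#Cc1ccc(OCOC)cc1
F3 | step 7 | 1-[4-methoxy-2,6-bis(methoxymethoxy)-3,5-diprenylphenyl]-3-[4-(methoxymethoxy)phenyl]prop-2-yn-1-one | COc1c(CC=C(C)C)c(OCOC)c(C(=O)C#Cc2ccc(OCOC)cc2)c(OCOC)c1CC=C(C)C
F4 | step 7 | 3-(diethylamino)-1-[4-methoxy-2,6-bis(methoxymethoxy)-3,5-diprenylphenyl]-3-[4-(methoxymethoxy)phenyl]prop-2-en-1-one (alkene geometry undefined) | COc1c(CC=C(C)C)c(OCOC)c(C(=O)C=C(N(CC)CC)c2ccc(OCOC)cc2)c(OCOC)c1CC=C(C)C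
F5 | step 7 | 5,4'-dihydroxy-7-methoxy-6,8-diprenylflavone | COc1c(CC=C(C)C)c(O)c2c(c1CC=C(C)C)oc(-c1ccc(O)cc1)cc2=O
F6 | step 9 | racemic 7-methoxy-5,4'-bis(methoxymethoxy)-6,8-diprenylflavanone | COc1c(CC=C(C)C)c(OCOC)c2c(c1CC=C(C)C)OC(c1ccc(OCOC)cc1)CC2=O
F7 | step 9 | (2R,4R)-7-methoxy-5,4'-bis(methoxymethoxy)-6,8-diprenylflavan-4-ol (2,4-cis) | COc1c(CC=C(C)C)c(OCOC)c2c(c1CC=C(C)C)O[C@@H](c1ccc(OCOC)cc1)C[C@H]2O
F8 | step 4 | 3-methoxy-2,4-diprenyl-1,5-bis{[2-(trimethylsilyl)ethoxy]methoxy}benzene | COc1c(CC=C(C)C)c(OCOCC[Si](C)(C)C)cc(OCOCC[Si](C)(C)C)c1CC=C(C)C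
F9 | step 4 | 2-iodo-5-methoxy-4,6-diprenyl-1,3-bis{[2-(trimethylsilyl)ethoxy]methoxy}benzene | COc1c(CC=C(C)C)c(OCOCC[Si](C)(C)C)c(I)c(OCOCC[Si](C)(C)C)c1CC=C(C)C
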